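**Plan**
Retrosynthetic cuts, in order: the two phenol masks and the C4 ketone (back to a C4 carbinol). Next, ring D at the C5'–CH= bond, its O4'–CMe2 bond traced back to a 1,1-dimethylpropargyl ether on O4'. Then C4–O and C3–H (hydroboration of a C3=C4 alkene), O1–C2 (Mitsunobu), and the C3=C4 and lactone O1–C2 bonds of a 3-arylcoumarin.
Enabling feature: O4' of ring B is the oxygen of ring D. It lies between oxygen-bearing C3' and unsubstituted C5', so a propargyl group on O4' can settle only on C5'. Ring D can therefore be closed last, after every reduction that its C=C bond would not survive.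
Forward order: rings A and B come from 5-methoxyresorcinol and 3,4-dihydroxybenzaldehyde. Ring C forms as a coumarin (step 7), is opened (step 8) and is reclosed as a 2H-chromene (step 9). Ring D forms in step 13.
Stereochemistry: C3 (R) is set together with C4 (S) by reagent-controlled syn hydroboration with IpcBH2 made from (−)-α-pinene. C4 is later erased by oxidation, and C3 becomes enolisable only in the last two steps, which are run without base.

Key step: step 13

Abbreviation: TOM = CH2OSi(i-Pr)3, so OTOM = OCH2OSi(i-Pr)3, a formaldehyde acetal that fluoride cleaves.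
Assumption: the face selectivity of IpcBH2 known for 1-arylcycloalkenes is taken to hold for the 3-aryl-2H-chromene of step 10. This calls for the reagent from (−)-α-pinene; if the sense proved opposite, the enantiomeric reagent would be used.

**Route**

Step 1
Reactants: 1 5-methoxyresorcinol
Product: 3 2,4-dihydroxy-6-methoxybenzaldehyde, via aryl iminium chloride 2 (not isolated)
Conditions: POCl3, DMF, MeCN, 0 °C → rt; then H2O, 50 °C
Reagents that add atoms: N,N-dimethylformamide, CN(C)C=O; water, O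
Why: Vilsmeier–Haack formylation of the phloroglucinol-type ring should favour the two equivalent carbons that lie between OH and OMe and para to the second OH over the single carbon between the two hydroxyls, and the minor symmetric isomer is removed by crystallisation.

Step 2
Reactants: 3 2,4-dihydroxy-6-methoxybenzaldehyde
Product: 4 2-hydroxy-6-methoxy-4-(OTOM)benzaldehyde
Conditions: TOMCl, i-Pr2NEt, CH2Cl2, 0 °C
Reagents that add atoms: (triisopropylsiloxy)methyl chloride, ClCO[Si](C(C)C)(C(C)C)C(C)C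
Why: In this Williamson-type alkylation with a chloromethyl ether the 2-OH is held back by its hydrogen bond to the aldehyde, so the more acidic and freer 4-OH reacts and receives a base-stable acetal that fluoride can still unlock.

Step 3
Reactants: 5 3,4-dihydroxybenzaldehyde
Product: 6 4-(benzyloxy)-3-hydroxybenzaldehyde
Conditions: BnCl, NaHCO3, NaI (catalytic), DMF, 40 °C
Reagents that add atoms: benzyl chloride, ClCc1ccccc1
Why: Williamson etherification under a weak base ionises only the 4-OH, whose phenoxide is conjugated with the para aldehyde, so the temporary benzyl group lands on the oxygen that later becomes O4' of ring D.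

Step 4
Reactants: 6 4-(benzyloxy)-3-hydroxybenzaldehyde
Product: 7 4-(benzyloxy)-3-(OTOM)benzaldehyde
Conditions: TOMCl, i-Pr2NEt, CH2Cl2, 0 °C → rt
Reagents that add atoms: (triisopropylsiloxy)methyl chloride, ClCO[Si](C(C)C)(C(C)C)C(C)C
Why: The same chloromethyl ether alkylation caps the remaining phenol, and the CH2O spacer is chosen because a silyl group bound directly to O3 could hop to the neighbouring O4 phenoxide that steps 11 and 12 expose.

Step 5
Reactants: 7 4-(benzyloxy)-3-(OTOM)benzaldehyde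
Product: 9 2-[4-(benzyloxy)-3-(OTOM)phenyl]acetaldehyde, via methyl enol ether 8 (not isolated)
Conditions: Ph3P(CH2OMe)Cl, KOt-Bu, THF, 0 °C → rt; then 2 M HCl, THF, rt
Reagents that add atoms: (methoxymethyl)triphenylphosphonium chloride, COC[P+](c1ccccc1)(c1ccccc1)c1ccccc1.[Cl-]; water, O
Why: Wittig methoxymethylenation followed by acid hydrolysis of enol ether 8 is the standard one-carbon homologation of an aromatic aldehyde, and the benzyl ether and TOM acetal tolerate butoxide and brief dilute acid.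

Step 6
Reactants: 9 2-[4-(benzyloxy)-3-(OTOM)phenyl]acetaldehyde
Product: 10 2-[4-(benzyloxy)-3-(OTOM)phenyl]acetic acid
Conditions: NaClO2, NaH2PO4, 2-methylbut-2-ene, t-BuOH/H2O, rt
Reagents that add atoms: sodium chlorite, [Na+].[O-]Cl=O
Why: Pinnick oxidation converts the sensitive arylacetaldehyde into the acid at mildly acidic pH, while 2-methylbut-2-ene traps the hypochlorous acid that could otherwise chlorinate the electron-rich ring.

Step 7
Reactants: 10 2-[4-(benzyloxy)-3-(OTOM)phenyl]acetic acid; 4 2-hydroxy-6-methoxy-4-(OTOM)benzaldehyde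
Product: 13 3-[4-(benzyloxy)-3-(OTOM)phenyl]-5-methoxy-7-(OTOM)-2H-chromen-2-one, via mixed anhydride 11 (not isolated), via aryl ester 12 (not isolated)
Conditions: Ac2O, Et3N, 110 °C
Reagents that add atoms: none
Why: In this Perkin–Oglialoro condensation the acid is activated as mixed anhydride 11 and acylates the phenol of 4 to give ester 12, whose doubly activated CH2 then condenses with the ortho aldehyde in an intramolecular aldol condensation that forms C3=C4 and ring C.

Step 8
Reactants: 13 3-arylcoumarin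
Product: 14 (Z)-2-[4-(benzyloxy)-3-(OTOM)phenyl]-3-[2-hydroxy-6-methoxy-4-(OTOM)phenyl]prop-2-en-1-ol
Conditions: i-Bu2AlH (excess), CH2Cl2, −78 → 0 °C; aqueous potassium sodium tartrate
Reagents that add atoms: none
Why: i-Bu2AlH reduces the unsaturated lactone in the 1,2 sense down to the allylic alcohol and phenol without touching the C=C bond, so the Z geometry imposed by the ring is kept.

Step 9
Reactants: 14 (Z)-allylic alcohol phenol
Product: 15 3-[4-(benzyloxy)-3-(OTOM)phenyl]-5-methoxy-7-(OTOM)-2H-chromene (isoflav-3-ene)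
Conditions: PPh3, DIAD, THF, 0 °C → rt
Reagents that add atoms: none
Why: Intramolecular Mitsunobu etherification activates the primary allylic alcohol and the Z-disposed phenol displaces it in a six-membered closure under neutral conditions that spare the acid-sensitive 2H-chromene.

Step 10
Reactants: 15 isoflav-3-ene
Product: 17 (3R,4S)-3-[4-(benzyloxy)-3-(OTOM)phenyl]-5-methoxy-7-(OTOM)chroman-4-ol (trans), via dialkylborane 16 (not isolated)
Conditions: (IpcBH2)2·TMEDA [from (−)-α-pinene], BF3·OEt2, THF, rt, filter; add 15, −25 → 0 °C; then NaOH, 30% H2O2, 0 °C → rt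
Reagents that add atoms: hydrogen peroxide, OO
Why: In this Brown asymmetric hydroboration IpcBH2 adds H and B syn across C3=C4 with boron at the less substituted C4, the isopinocampheyl group selects the alkene face as it does for 1-arylcycloalkenes so that hydrogen delivery makes C3 (R), and stereoretentive peroxide oxidation of the C4–B bond of 16 turns the syn adduct into the trans (3R,4S) carbinol.

Step 11
Reactants: 17 (3R,4S)-4'-O-benzyl isoflavan-4-ol
Product: 18 (3R,4S)-3-[4-hydroxy-3-(OTOM)phenyl]-5-methoxy-7-(OTOM)chroman-4-ol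
Conditions: H2 (1 atm), 10% Pd/C, NaHCO3, EtOAc, rt
Reagents that add atoms: none
Why: Catalytic hydrogenolysis cleaves the aryl benzyl ether rapidly under neutral buffered conditions, under which isoflavan-4-ols are known to persist, and no C=C bond is present at this stage.

Step 12
Reactants: 18 (3R,4S)-4'-phenol; 19 3-chloro-3-methylbut-1-yne
Product: 20 (3R,4S)-5-methoxy-3-{4-[(2-methylbut-3-yn-2-yl)oxy]-3-(OTOM)phenyl}-7-(OTOM)chroman-4-ol
Conditions: DBU, CuCl2·2H2O (1 mol %), MeCN, 0 °C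
Reagents that add atoms: none
Why: Copper-catalysed propargylic substitution of the tertiary chloride by the phenol proceeds at 0 °C, the far less acidic C4 alcohol stays untouched, and the acetal at O3' cannot migrate to the O4' phenoxide.

Step 13
Reactants: 20 (3R,4S)-4'-O-(1,1-dimethylpropargyl) isoflavan-4-ol
Product: 24 (3R,4S)-3-[2,2-dimethyl-8-(OTOM)-2H-chromen-6-yl]-5-methoxy-7-(OTOM)chroman-4-ol, via allenyl dienone 21 (not isolated), via allenyl phenol 22 (not isolated), via quinone methide 23 (not isolated)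
Conditions: PhNEt2 (degassed), 160 °C, argon; solvent distilled off in vacuo, Et3N-washed silica
Reagents that add atoms: none
Why: Heating starts an aromatic propargyl Claisen [3,3] shift in which the O4'–CMe2 bond breaks and the alkyne terminus bonds to C5', giving dienone 21, which tautomerises to o-allenylphenol 22. A 1,5-hydrogen shift from the phenol OH to the central allene carbon gives (Z)-o-quinone methide 23, and a disrotatory oxa-6π electrocyclisation re-forms the O4'–CMe2 bond and closes the six-membered pyran ring D. This is the known thermal conversion of aryl 1,1-dimethylpropargyl ethers into 2,2-dimethyl-2H-chromenes, which the gem-dimethyl group accelerates. The step needs regioselectivity between the two carbons ortho to O4', and the substrate secures it because C3' carries the acetal oxygen, so a shift to C3' is reversible and unproductive and only the adduct at C5'–H can rearomatise. No lasting stereocentre is created (the sp3 C5' of 21 disappears on tautomerisation), and C3 cannot epimerise because C4 is still a carbinol. The weakly basic solvent keeps the medium free of acid, so the electron-rich C4 benzylic alcohol, with every phenolic oxygen of ring A capped, should neither ionise nor dehydrate.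

Step 14
Reactants: 24 (3R,4S)-pyrano-isoflavan-4-ol
Product: 25 (3R)-3-[2,2-dimethyl-8-(OTOM)-2H-chromen-6-yl]-5-methoxy-7-(OTOM)chroman-4-one
Conditions: Dess–Martin periodinane, NaHCO3, CH2Cl2, 0 °C → rt
Reagents that add atoms: none
Why: Dess–Martin oxidation works at or below room temperature in a bicarbonate-buffered, non-enolising medium, so the hindered benzylic carbinol becomes the ketone while the now acidic C3–H keeps its configuration.

Step 15
Reactants: 25 (3R)-bis(TOM) isoflavanone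
Product: 27 (3R)-7-hydroxy-3-(8-hydroxy-2,2-dimethyl-2H-chromen-6-yl)-5-methoxychroman-4-one, via bis hemiacetal 26 (not isolated)
Conditions: HF·pyridine, pyridine, THF, 0 °C → rt; pH 7 phosphate buffer work-up
Reagents that add atoms: none
Why: Fluoride-induced desilylation under pyridine-buffered, weakly acidic conditions gives bis hemiacetal 26, which sheds formaldehyde on neutral work-up, so both phenols are freed without base that would enolise C3 and without strong acid that would attack the chromene.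

**Compound list**
1 | 5-methoxyresorcinol | COc1cc(O)cc(O)c1 | starting material
2 | [(2,4-dihydroxy-6-methoxyphenyl)methylidene]dimethyliminium chloride | COc1cc(O)cc(O)c1C=[N+](C)C.[Cl-] | intermediate
3 | 2,4-dihydroxy-6-methoxybenzaldehyde | COc1cc(O)cc(O)c1C=O | intermediate
4 | 2-hydroxy-6-methoxy-4-[(triisopropylsiloxy)methoxy]benzaldehyde | COc1cc(OCO[Si](C(C)C)(C(C)C)C(C)C)cc(O)c1C=O | intermediate
5 | 3,4-dihydroxybenzaldehyde | O=Cc1ccc(O)c(O)c1 | starting material
6 | 4-(benzyloxy)-3-hydroxybenzaldehyde | O=Cc1ccc(OCc2ccccc2)c(O)c1 | intermediate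
7 | 4-(benzyloxy)-3-[(triisopropylsiloxy)methoxy]benzaldehyde | O=Cc1ccc(OCc2ccccc2)c(OCO[Si](C(C)C)(C(C)C)C(C)C)c1 | intermediate
8 | 1-(benzyloxy)-4-(2-methoxyvinyl)-2-(OTOM)benzene, E/Z mixture | COC=Cc1ccc(OCc2ccccc2)c(OCO[Si](C(C)C)(C(C)C)C(C)C)c1 | intermediate
9 | 2-[4-(benzyloxy)-3-(OTOM)phenyl]acetaldehyde | O=CCc1ccc(OCc2ccccc2)c(OCO[Si](C(C)C)(C(C)C)C(C)C)c1 | intermediate
10 | 2-[4-(benzyloxy)-3-(OTOM)phenyl]acetic acid | OC(=O)Cc1ccc(OCc2ccccc2)c(OCO[Si](C(C)C)(C(C)C)C(C)C)c1 | intermediate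
11 | acetic 2-[4-(benzyloxy)-3-(OTOM)phenyl]acetic anhydride | CC(=O)OC(=O)Cc1ccc(OCc2ccccc2)c(OCO[Si](C(C)C)(C(C)C)C(C)C)c1 | intermediate
12 | 2-formyl-3-methoxy-5-(OTOM)phenyl 2-[4-(benzyloxy)-3-(OTOM)phenyl]acetate | COc1cc(OCO[Si](C(C)C)(C(C)C)C(C)C)cc(OC(=O)Cc2ccc(OCc3ccccc3)c(OCO[Si](C(C)C)(C(C)C)C(C)C)c2)c1C=O | intermediate
13 | 3-[4-(benzyloxy)-3-(OTOM)phenyl]-5-methoxy-7-(OTOM)-2H-chromen-2-one | COc1cc(OCO[Si](C(C)C)(C(C)C)C(C)C)cc2c1C=C(c1ccc(OCc3ccccc3)c(OCO[Si](C(C)C)(C(C)C)C(C)C)c1)C(=O)O2 | intermediate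
14 | (Z)-2-[4-(benzyloxy)-3-(OTOM)phenyl]-3-[2-hydroxy-6-methoxy-4-(OTOM)phenyl]prop-2-en-1-ol | OC/C(c1ccc(OCc2ccccc2)c(OCO[Si](C(C)C)(C(C)C)C(C)C)c1)=C\c1c(O)cc(OCO[Si](C(C)C)(C(C)C)C(C)C)cc1OC | intermediate
15 | 3-[4-(benzyloxy)-3-(OTOM)phenyl]-5-methoxy-7-(OTOM)-2H-chromene | COc1cc(OCO[Si](C(C)C)(C(C)C)C(C)C)cc2c1C=C(c1ccc(OCc3ccccc3)c(OCO[Si](C(C)C)(C(C)C)C(C)C)c1)CO2 | intermediate
16 | (isopinocampheyl)[trans-3-aryl-5-methoxy-7-(OTOM)chroman-4-yl]borane, boron on C4 anti to the C3 aryl group | COc1cc(OCO[Si](C(C)C)(C(C)C)C(C)C)cc2c1[C@@H](B[C@H]3C[C@H]4C[C@@H]([C@@H]3C)C4(C)C)[C@H](c1ccc(OCc3ccccc3)c(OCO[Si](C(C)C)(C(C)C)C(C)C)c1)CO2 | intermediate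
17 | (3R,4S)-3-[4-(benzyloxy)-3-(OTOM)phenyl]-5-methoxy-7-(OTOM)chroman-4-ol | COc1cc(OCO[Si](C(C)C)(C(C)C)C(C)C)cc2c1[C@@H](O)[C@H](c1ccc(OCc3ccccc3)c(OCO[Si](C(C)C)(C(C)C)C(C)C)c1)CO2 | intermediate
18 | (3R,4S)-3-[4-hydroxy-3-(OTOM)phenyl]-5-methoxy-7-(OTOM)chroman-4-ol | COc1cc(OCO[Si](C(C)C)(C(C)C)C(C)C)cc2c1[C@@H](O)[C@H](c1ccc(O)c(OCO[Si](C(C)C)(C(C)C)C(C)C)c1)CO2 | intermediate
19 | 3-chloro-3-methylbut-1-yne | CC(C)(Cl)C#C | starting material
20 | (3R,4S)-5-methoxy-3-{4-[(2-methylbut-3-yn-2-yl)oxy]-3-(OTOM)phenyl}-7-(OTOM)chroman-4-ol | COc1cc(OCO[Si](C(C)C)(C(C)C)C(C)C)cc2c1[C@@H](O)[C@H](c1ccc(OC(C)(C)C#C)c(OCO[Si](C(C)C)(C(C)C)C(C)C)c1)CO2 | intermediate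
21 | ring B as 6-(3-methylbuta-1,2-dienyl)-2-(OTOM)cyclohexa-2,4-dienone, joined at its C4 to C3 of the (3R,4S)-chromanol, C5' unassigned | COc1cc(OCO[Si](C(C)C)(C(C)C)C(C)C)cc2c1[C@@H](O)[C@H](C1=CC(C=C=C(C)C)C(=O)C(OCO[Si](C(C)C)(C(C)C)C(C)C)=C1)CO2 | intermediate
22 | (3R,4S)-3-[4-hydroxy-3-(3-methylbuta-1,2-dienyl)-5-(OTOM)phenyl]-5-methoxy-7-(OTOM)chroman-4-ol | COc1cc(OCO[Si](C(C)C)(C(C)C)C(C)C)cc2c1[C@@H](O)[C@H](c1cc(OCO[Si](C(C)C)(C(C)C)C(C)C)c(O)c(C=C=C(C)C)c1)CO2 | intermediate
23 | ring B as (Z)-6-(3-methylbut-2-enylidene)-2-(OTOM)cyclohexa-2,4-dienone, joined at its C4 to C3 of the (3R,4S)-chromanol | COc1cc(OCO[Si](C(C)C)(C(C)C)C(C)C)cc2c1[C@@H](O)[C@H](C1=C/C(=C/C=C(C)C)C(=O)C(OCO[Si](C(C)C)(C(C)C)C(C)C)=C1)CO2 | intermediate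
24 | (3R,4S)-3-[2,2-dimethyl-8-(OTOM)-2H-chromen-6-yl]-5-methoxy-7-(OTOM)chroman-4-ol | COc1cc(OCO[Si](C(C)C)(C(C)C)C(C)C)cc2c1[C@@H](O)[C@H](c1cc(OCO[Si](C(C)C)(C(C)C)C(C)C)c3c(c1)C=CC(C)(C)O3)CO2 | intermediate
25 | (3R)-3-[2,2-dimethyl-8-(OTOM)-2H-chromen-6-yl]-5-methoxy-7-(OTOM)chroman-4-one | COc1cc(OCO[Si](C(C)C)(C(C)C)C(C)C)cc2c1C(=O)[C@H](c1cc(OCO[Si](C(C)C)(C(C)C)C(C)C)c3c(c1)C=CC(C)(C)O3)CO2 | intermediate
26 | (3R)-7-(hydroxymethoxy)-3-[8-(hydroxymethoxy)-2,2-dimethyl-2H-chromen-6-yl]-5-methoxychroman-4-one | COc1cc(OCO)cc2c1C(=O)[C@H](c1cc(OCO)c3c(c1)C=CC(C)(C)O3)CO2 | intermediate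
27 | (3R)-7-hydroxy-3-(8-hydroxy-2,2-dimethyl-2H-chromen-6-yl)-5-methoxychroman-4-one | COc1cc(O)cc2c1C(=O)[C@H](c1cc(O)c3c(c1)C=CC(C)(C)O3)CO2 | target

**Step count**
Total steps: 15. Longest linear sequence: 13 (steps 3 to 15, from 3,4-dihydroxybenzaldehyde).

**Steps most likely to fail**

Step 10. C4 is crowded by the peri 5-OMe group and the alkene is polarised by the donor-rich ring A.
- The addition may therefore be slow or lose facial discrimination.
- The reagent may shed α-pinene.
- Boron may go to C3, from where the aryloxide on C2 would be expelled.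

The fallback sets out from 10 together with 4 and comes back at 17. It sets C3 and C4 by an auxiliary-controlled Evans syn aldol instead of by addition to an alkene. Aldehyde 4 is O-allylated (allyl bromide, K2CO3, DMF) to 2-(allyloxy)-6-methoxy-4-(OTOM)benzaldehyde F1. Acid 10 is coupled (DCC, DMAP, CH2Cl2) with (S)-4-benzyloxazolidin-2-one to the N-arylacetyl imide F2. F2 and F1 are combined under Bu2BOTf and i-Pr2NEt in CH2Cl2 at −78 °C to give the (2S,3S)-syn aldol F3. LiBH4 in THF/MeOH releases the auxiliary and gives the (1S,2R)-1,3-diol F4. Pd(PPh3)4 with morpholine removes the allyl group to give the phenol diol F5. PPh3 and DIAD then close O1–C2 at the primary alcohol to give 17, because the syn relationship of the open chain maps onto the trans relationship in ring C.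

Step 13. Prolonged heating may cause loss of water from the very electron-rich C4 carbinol. This would regenerate a C3=C4 alkene and erase the stereocentre. The fallback sets out from 20 and comes back at 24, and it masks the carbinol before the rearrangement. TESCl and imidazole in DMF give the C4 triethylsilyl ether of the propargyl ether F6. The same thermal rearrangement gives the C4 triethylsilyl ether of the chromene F7. One equivalent of TBAF in THF at 0 °C removes the secondary TES group well before the hindered TOM silyl groups and returns 24. Basic fluoride is harmless here because C3 is not yet enolisable.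

Step 15. The hindered silyl groups of the TOM acetals are cleaved slowly, and long exposure may allow enolisation and erosion of configuration at C3. The fallback sets out from 24 and comes back at 27, and it moves the slow unmasking to the carbinol stage.
- TBAF in THF at rt converts 24 into the free diphenol carbinol F8.
- TBSCl and imidazole in CH2Cl2 at 0 °C silylate only the two phenols to give the bis(aryl TBS ether) F9. Silyl migration is no longer possible because O4' is locked in ring D.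
- Dess–Martin periodinane with NaHCO3 gives the bis(TBS) isoflavanone F10.
- Brief treatment with HF·pyridine and pyridine in THF at 0 °C cleaves the labile aryl silyl ethers to give 27.

**Further compounds**
F1 | step 10 | 2-(allyloxy)-6-methoxy-4-(OTOM)benzaldehyde | COc1cc(OCO[Si](C(C)C)(C(C)C)C(C)C)cc(OCC=C)c1C=O
F2 | step 10 | (S)-4-benzyl-3-{2-[4-(benzyloxy)-3-(OTOM)phenyl]acetyl}oxazolidin-2-one | O=C(Cc1ccc(OCc2ccccc2)c(OCO[Si](C(C)C)(C(C)C)C(C)C)c1)N1C(=O)OC[C@@H]1Cc1ccccc1
F3 | step 10 | (S)-4-benzyl-3-{(2S,3S)-3-[2-(allyloxy)-6-methoxy-4-(OTOM)phenyl]-2-[4-(benzyloxy)-3-(OTOM)phenyl]-3-hydroxypropanoyl}oxazolidin-2-one | COc1cc(OCO[Si](C(C)C)(C(C)C)C(C)C)cc(OCC=C)c1[C@@H](O)[C@H](c1ccc(OCc2ccccc2)c(OCO[Si](C(C)C)(C(C)C)C(C)C)c1)C(=O)N1C(=O)OC[C@@H]1Cc1ccccc1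
F4 | step 10 | (1S,2R)-1-[2-(allyloxy)-6-methoxy-4-(OTOM)phenyl]-2-[4-(benzyloxy)-3-(OTOM)phenyl]propane-1,3-diol | COc1cc(OCO[Si](C(C)C)(C(C)C)C(C)C)cc(OCC=C)c1[C@@H](O)[C@H](c1ccc(OCc2ccccc2)c(OCO[Si](C(C)C)(C(C)C)C(C)C)c1)CO
F5 | step 10 | (1S,2R)-2-[4-(benzyloxy)-3-(OTOM)phenyl]-1-[2-hydroxy-6-methoxy-4-(OTOM)phenyl]propane-1,3-diol | COc1cc(OCO[Si](C(C)C)(C(C)C)C(C)C)cc(O)c1[C@@H](O)[C@H](c1ccc(OCc2ccccc2)c(OCO[Si](C(C)C)(C(C)C)C(C)C)c1)CO
F6 | step 13 | C4 triethylsilyl ether of 20 | COc1cc(OCO[Si](C(C)C)(C(C)C)C(C)C)cc2c1[C@@H](O[Si](CC)(CC)CC)[C@H](c1ccc(OC(C)(C)C#C)c(OCO[Si](C(C)C)(C(C)C)C(C)C)c1)CO2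
F7 | step 13 | C4 triethylsilyl ether of 24 | COc1cc(OCO[Si](C(C)C)(C(C)C)C(C)C)cc2c1[C@@H](O[Si](CC)(CC)CC)[C@H](c1cc(OCO[Si](C(C)C)(C(C)C)C(C)C)c3c(c1)C=CC(C)(C)O3)CO2
F8 | step 15 | (3R,4S)-3-(8-hydroxy-2,2-dimethyl-2H-chromen-6-yl)-5-methoxychroman-4,7-diol | COc1cc(O)cc2c1[C@@H](O)[C@H](c1cc(O)c3c(c1)C=CC(C)(C)O3)CO2
F9 | step 15 | (3R,4S)-7-(TBSO)-3-[8-(TBSO)-2,2-dimethyl-2H-chromen-6-yl]-5-methoxychroman-4-ol | COc1cc(O[Si](C)(C)C(C)(C)C)cc2c1[C@@H](O)[C@H](c1cc(O[Si](C)(C)C(C)(C)C)c3c(c1)C=CC(C)(C)O3)CO2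
F10 | step 15 | (3R)-7-(TBSO)-3-[8-(TBSO)-2,2-dimethyl-2H-chromen-6-yl]-5-methoxychroman-4-one | COc1cc(O[Si](C)(C)C(C)(C)C)cc2c1C(=O)[C@H](c1cc(O[Si](C)(C)C(C)(C)C)c3c(c1)C=CC(C)(C)O3)CO2
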